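**Retrosynthetic overview**
- The arene is bought as 2-bromo-6-methylphenol. No ring is built; its para-oxygen is added last (phenol → para-quinone → hydroquinone), so the quinone ring is only transient.
- The aryl–CH2 bond comes from a B-alkyl Suzuki coupling of the hydroborated vinyl carbinol of a C20 hydroxy acid.
- The key bond is C8–C9 of that acid, between two allylic carbons that are both electrophilic in their parent halides. The geranyl-derived carbon is polarity-reversed as an α-sulfonyl carbanion (a d1 synthon, used as its carboxylate dianion) and alkylated with a linalool-derived allylic bromide; the sulfone is cut out in the same flask.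
- The stereocentre comes from (R)-linalool and is never touched. The E-olefins come from the geranyl and linalool skeletons and from two E-selective SeO2 oxidations.

Assumption: (R)-(−)-linalool is bought in high enantiomeric purity (≥97% ee); its ee becomes the ee of the target.

**Step 1**
Reactants: 1 geranyl bromide [(2E)-1-bromo-3,7-dimethylocta-2,6-diene]
Product: 2 geranyl phenyl sulfone {[(2E)-3,7-dimethylocta-2,6-dien-1-yl]sulfonyl}benzene
Conditions: PhSO2Na (1.3 equiv), DMF, rt, 12 h
Reagents that add atoms: sodium benzenesulfinate, [Na+].[O-]S(=O)c1ccccc1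
Why: The ambident sulfinate alkylates at sulfur by SN2 at the primary allylic bromide (sulfinate S-alkylation), which leaves the 2E olefin untouched and installs the group that later makes C-1 nucleophilic.

**Step 2**
Reactants: 2 geranyl phenyl sulfone
Product: 3 (2E,6E)-2,6-dimethyl-8-(phenylsulfonyl)octa-2,6-dien-1-ol
Conditions: SeO2 (0.3 equiv), t-BuOOH (70% aq., 3 equiv), salicylic acid (0.1 equiv), CH2Cl2, 0 °C → rt, 24 h
Reagents that add atoms: tert-butyl hydroperoxide, CC(C)(C)OO; selenium dioxide (catalytic oxygen relay), O=[Se]=O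
Why: Sharpless SeO2/t-BuOOH allylic oxidation (ene reaction, then [2,3]-sigmatropic shift) attacks only the E-methyl of the electron-rich terminal olefin, because the 2,3-olefin is deactivated by the allylic sulfone, and gives the E-allylic alcohol.

**Step 3**
Reactants: 3 (2E,6E)-2,6-dimethyl-8-(phenylsulfonyl)octa-2,6-dien-1-ol
Product: 5 (2E,6E)-2,6-dimethyl-8-(phenylsulfonyl)octa-2,6-dienoic acid, via sulfonyl enal 4 (not isolated)
Conditions: TEMPO (0.1 equiv), PhI(OAc)2 (1.1 equiv), CH2Cl2, rt; then NaClO2, NaH2PO4, 2-methyl-2-butene, t-BuOH/H2O, 0 °C → rt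
Reagents that add atoms: sodium chlorite, [Na+].[O-]Cl=O
Why: Oxoammonium oxidation (TEMPO/PhI(OAc)2) takes the primary allylic alcohol only to the enal, and Pinnick chlorite oxidation then gives the acid without touching olefin geometry or the sulfone; any enal already formed in step 2 converges here.

**Step 4**
Reactants: 6 (R)-(−)-linalool [(3R)-3,7-dimethylocta-1,6-dien-3-ol]
Product: 7 (2E,6R)-2,6-dimethylocta-2,7-diene-1,6-diol
Conditions: SeO2 (0.3 equiv), t-BuOOH (70% aq., 3 equiv), salicylic acid (0.1 equiv), CH2Cl2, 0 °C → rt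
Reagents that add atoms: tert-butyl hydroperoxide, CC(C)(C)OO; selenium dioxide (catalytic oxygen relay), O=[Se]=O
Why: The same Sharpless SeO2/t-BuOOH allylic oxidation attacks only the trisubstituted olefin (the vinyl group has no allylic hydrogen) at its E-methyl and gives the E-allylic alcohol; the (R)-carbinol centre comes from the chiral pool and is not involved.

**Step 5**
Reactants: 7 (2E,6R)-2,6-dimethylocta-2,7-diene-1,6-diol
Product: 8 (3R,6E)-8-bromo-3,7-dimethylocta-1,6-dien-3-ol
Conditions: NBS (1.15 equiv), Me2S (1.3 equiv), CH2Cl2, −30 → 0 °C; used crude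
Reagents that add atoms: N-bromosuccinimide, O=C1CCC(=O)N1Br
Why: Corey–Kim halogenation: the succinimidosulfonium salt activates only the unhindered primary allylic hydroxyl and bromide displaces dimethyl sulfoxide by SN2 under neutral conditions, so the tertiary allylic alcohol neither reacts nor transposes.

**Step 6 (key step)**
Reactants: 5 (2E,6E)-2,6-dimethyl-8-(phenylsulfonyl)octa-2,6-dienoic acid; 8 (3R,6E)-8-bromo-3,7-dimethylocta-1,6-dien-3-ol
Product: 11 (2E,6E,10E,14R)-14-hydroxy-2,6,10,14-tetramethylhexadeca-2,6,10,15-tetraenoic acid, via dilithio sulfonyl carboxylate 9 (not isolated), via lithium sulfonyl carboxylate adduct 10 (not isolated)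
Conditions: 5, LiN(SiMe3)2 (2.1 equiv), THF, −78 °C, 30 min; 8 (1.2 equiv), −78 → −20 °C; then Pd(dppp)Cl2 (5 mol%), LiBHEt3 (5 equiv), 0 °C → rt; dilute HCl to pH 4 at 0 °C
Reagents that add atoms: none
Why: C-1 of the geranyl unit, natively an allylic electrophile, is made nucleophilic as the α-sulfonyl carbanion (a d1 synthon; the carboxyl is masked as its lithium salt, and the tertiary OH of 8, about nine pK units less acidic than the sulfone, is left alone) and displaces the primary allylic bromide by SN2 (Julia–Biellmann-type allylic sulfone alkylation of a sulfonyl carboxylate dianion), joining two carbons that are both electrophilic in their parent allylic halides; zerovalent palladium then ionises the allylic sulfone and LiBHEt3 delivers hydride to the less substituted allyl terminus (Inomata–Kotake desulfonylation), so the 6,7-olefin stays in place as E, the transient C-8 centre is erased and the (R)-carbinol centre is untouched.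

**Step 7**
Reactants: 11 (2E,6E,10E,14R)-14-hydroxy-2,6,10,14-tetramethylhexadeca-2,6,10,15-tetraenoic acid; 12 2-bromo-6-methylphenol
Product: 14 (2E,6E,10E,14R)-14-hydroxy-16-(2-hydroxy-3-methylphenyl)-2,6,10,14-tetramethylhexadeca-2,6,10-trienoic acid, via tris(9-borabicyclononyl) adduct 13 (not isolated)
Conditions: 9-BBN (9-borabicyclo[3.3.1]nonane, 3.3 equiv), THF, 0 °C → rt, 3 h; then 12 (1.2 equiv), Pd(OAc)2 (5 mol%), SPhos (2-dicyclohexylphosphino-2′,6′-dimethoxybiphenyl, 10 mol%), aq. K3PO4 (6 equiv), THF/H2O, 60 °C, degassed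
Reagents that add atoms: none
Why: 9-BBN hydroborates only the monosubstituted vinyl group at its terminus (the trisubstituted olefins are inert at rt, and the OH and CO2H groups each consume one equivalent as O–B derivatives), and B-alkyl Suzuki–Miyaura coupling with an electron-rich phosphine joins C-16 to the aryl bromide as its phenoxide; the stereocentre is not involved.

**Step 8**
Reactants: 14 (2E,6E,10E,14R)-14-hydroxy-16-(2-hydroxy-3-methylphenyl)-2,6,10,14-tetramethylhexadeca-2,6,10-trienoic acid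
Product: 16 (2E,6E,10E,14R)-16-(2,5-dihydroxy-3-methylphenyl)-14-hydroxy-2,6,10,14-tetramethylhexadeca-2,6,10-trienoic acid (the target), via para-quinone 15 (not isolated)
Conditions: K2[ON(SO3)2] (2.5 equiv), KH2PO4 buffer (pH 6), acetone/H2O, 0 °C → rt; then Na2S2O4, EtOAc/H2O, rt, argon
Reagents that add atoms: dipotassium nitrosodisulfonate, [K+].[K+].[O]N(S(=O)(=O)[O-])S(=O)(=O)[O-]
Why: Teuber oxidation: the nitrosodisulfonate radical oxidises the 2,6-dialkylphenol at its free para position to the para-quinone under buffered neutral conditions that spare the olefins and the tertiary alcohol, and dithionite reduces the quinone to the hydroquinone without acid, which avoids chroman formation.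

**Compound list**
1 | geranyl bromide, (2E)-1-bromo-3,7-dimethylocta-2,6-diene | CC(C)=CCC/C(C)=C/CBr | starting material
2 | geranyl phenyl sulfone, {[(2E)-3,7-dimethylocta-2,6-dien-1-yl]sulfonyl}benzene | CC(C)=CCC/C(C)=C/CS(=O)(=O)c1ccccc1 | intermediate
3 | (2E,6E)-2,6-dimethyl-8-(phenylsulfonyl)octa-2,6-dien-1-ol | OC/C(C)=C/CC/C(C)=C/CS(=O)(=O)c1ccccc1 | intermediate
4 | (2E,6E)-2,6-dimethyl-8-(phenylsulfonyl)octa-2,6-dienal (formed in the flask) | O=C/C(C)=C/CC/C(C)=C/CS(=O)(=O)c1ccccc1 | intermediate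
5 | (2E,6E)-2,6-dimethyl-8-(phenylsulfonyl)octa-2,6-dienoic acid | OC(=O)/C(C)=C/CC/C(C)=C/CS(=O)(=O)c1ccccc1 | intermediate
6 | (R)-(−)-linalool, (3R)-3,7-dimethylocta-1,6-dien-3-ol | CC(C)=CCC[C@@](C)(O)C=C | starting material
7 | (2E,6R)-2,6-dimethylocta-2,7-diene-1,6-diol | OC/C(C)=C/CC[C@@](C)(O)C=C | intermediate
8 | (3R,6E)-8-bromo-3,7-dimethylocta-1,6-dien-3-ol | BrC/C(C)=C/CC[C@@](C)(O)C=C | intermediate
9 | dilithium salt of the carboxylate/α-sulfonyl carbanion of 5 (formed in the flask) | [Li+].[Li+].[O-]C(=O)/C(C)=C/CC/C(C)=C/[CH-]S(=O)(=O)c1ccccc1 | intermediate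
10 | lithium (2E,6E,10E,14R)-14-hydroxy-2,6,10,14-tetramethyl-8-(phenylsulfonyl)hexadeca-2,6,10,15-tetraenoate, both C-8 epimers (formed in the flask) | [Li+].[O-]C(=O)/C(C)=C/CC/C(C)=C/C(S(=O)(=O)c1ccccc1)C/C(C)=C/CC[C@@](C)(O)C=C | intermediate
11 | (2E,6E,10E,14R)-14-hydroxy-2,6,10,14-tetramethylhexadeca-2,6,10,15-tetraenoic acid | OC(=O)/C(C)=C/CC/C(C)=C/CC/C(C)=C/CC[C@@](C)(O)C=C | intermediate
12 | 2-bromo-6-methylphenol | Cc1cccc(Br)c1O | starting material
13 | tris(9-borabicyclo[3.3.1]nonan-9-yl) derivative of 11: alkylborane at C-16, O–B bonds at the C-14 alkoxide and the carboxylate, C-14 configuration unchanged (formed in the flask) | O=C(OB1C2CCCC1CCC2)/C(C)=C/CC/C(C)=C/CC/C(C)=C/CC[C@@](C)(OB1C2CCCC1CCC2)CCB1C2CCCC1CCC2 | intermediate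
14 | (2E,6E,10E,14R)-14-hydroxy-16-(2-hydroxy-3-methylphenyl)-2,6,10,14-tetramethylhexadeca-2,6,10-trienoic acid | OC(=O)/C(C)=C/CC/C(C)=C/CC/C(C)=C/CC[C@@](C)(O)CCc1cccc(C)c1O | intermediate
15 | (2E,6E,10E,14R)-14-hydroxy-2,6,10,14-tetramethyl-16-(5-methyl-3,6-dioxocyclohexa-1,4-dien-1-yl)hexadeca-2,6,10-trienoic acid (formed in the flask) | OC(=O)/C(C)=C/CC/C(C)=C/CC/C(C)=C/CC[C@@](C)(O)CCC1=CC(=O)C=C(C)C1=O | intermediate
16 | (2E,6E,10E,14R)-16-(2,5-dihydroxy-3-methylphenyl)-14-hydroxy-2,6,10,14-tetramethylhexadeca-2,6,10-trienoic acid, CNP0309820.1 | C/C(=C\CC/C(C)=C/CC[C@@](C)(O)CCc1cc(O)cc(C)c1O)CC/C=C(\C)C(=O)O | target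

**Step count**
Total step count: 8. Longest linear sequence: 6 steps (steps 1, 2, 3, 6, 7, 8, from geranyl bromide); the linalool branch (steps 4 and 5) joins at step 6.

**Steps most likely to fail, with fallbacks**

Step 6 (dianion alkylation with an unprotected hydroxy bromide, then desulfonylation in the same flask). The fallback sets out from 2 and 8 and comes back at 11; it puts the carboxyl group on after the C–C bond instead of before, and isolates each stage. Geranyl phenyl sulfone 2 is lithiated as a simple monoanion (n-BuLi, THF, −78 °C, 1.5-fold excess) and alkylated with 8 to give (3R,6E,10E)-3,7,11,15-tetramethyl-9-(phenylsulfonyl)hexadeca-1,6,10,14-tetraen-3-ol F1. This is desulfonylated with Pd(dppp)Cl2 and LiBHEt3 to (R)-geranyllinalool, (3R,6E,10E)-3,7,11,15-tetramethylhexadeca-1,6,10,14-tetraen-3-ol F2. SeO2/t-BuOOH oxidation of the terminal E-methyl gives (2E,6E,10E,14R)-2,6,10,14-tetramethylhexadeca-2,6,10,15-tetraene-1,14-diol F3. TEMPO/PhI(OAc)2 then gives (2E,6E,10E,14R)-14-hydroxy-2,6,10,14-tetramethylhexadeca-2,6,10,15-tetraenal F4, and NaClO2 oxidation gives 11.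

Step 7 (hydroboration of a hydroxy acid and B-alkyl coupling with a free ortho-bromophenol). The fallback sets out from 11 and 12 and comes back at 14; the aryl–carbon bond is made by carbopalladation instead of through boron. Mizoroki–Heck arylation of the vinyl carbinol (Pd(OAc)2, tri-o-tolylphosphine, Et3N, DMF, 100 °C) cannot eliminate toward the fully substituted carbinol carbon, so it gives (2E,6E,10E,14R,15E)-14-hydroxy-16-(2-hydroxy-3-methylphenyl)-2,6,10,14-tetramethylhexadeca-2,6,10,15-tetraenoic acid F5. Diimide (2-nitrobenzenesulfonyl hydrazide, Et3N, CH2Cl2, rt) reduces the 1,2-disubstituted styrenyl double bond much faster than the trisubstituted ones and gives 14.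

Step 8 (Teuber oxidation on the polyene hydroxy acid and isolation of the air-sensitive hydroquinone). The fallback sets out from 12, uses the borane 13 made from 11 as in step 7, and comes back at 16; the ring oxidation is moved to the small arene and the hydroquinone is carried protected. 12 is oxidised with K2[ON(SO3)2] to 2-bromo-6-methylcyclohexa-2,5-diene-1,4-dione F6 and reduced with Na2S2O4 to 2-bromo-6-methylbenzene-1,4-diol F7. Silylation (t-BuMe2SiCl, imidazole, DMF) gives [(2-bromo-6-methyl-1,4-phenylene)bis(oxy)]bis(tert-butyldimethylsilane) F8. B-alkyl Suzuki coupling of 13 with F8 (Pd(OAc)2, SPhos, K3PO4, THF, 50 °C) gives (2E,6E,10E,14R)-16-{2,5-bis[(tert-butyldimethylsilyl)oxy]-3-methylphenyl}-14-hydroxy-2,6,10,14-tetramethylhexadeca-2,6,10-trienoic acid F9, and Bu4NF buffered with AcOH (THF, 0 °C, argon) gives 16.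

**Further compounds**
F1 | step 6 | (3R,6E,10E)-3,7,11,15-tetramethyl-9-(phenylsulfonyl)hexadeca-1,6,10,14-tetraen-3-ol (both C-9 epimers) | CC(C)=CCC/C(C)=C/C(S(=O)(=O)c1ccccc1)C/C(C)=C/CC[C@@](C)(O)C=C
F2 | step 6 | (3R,6E,10E)-3,7,11,15-tetramethylhexadeca-1,6,10,14-tetraen-3-ol | CC(C)=CCC/C(C)=C/CC/C(C)=C/CC[C@@](C)(O)C=C
F3 | step 6 | (2E,6E,10E,14R)-2,6,10,14-tetramethylhexadeca-2,6,10,15-tetraene-1,14-diol | OC/C(C)=C/CC/C(C)=C/CC/C(C)=C/CC[C@@](C)(O)C=C
F4 | step 6 | (2E,6E,10E,14R)-14-hydroxy-2,6,10,14-tetramethylhexadeca-2,6,10,15-tetraenal | O=C/C(C)=C/CC/C(C)=C/CC/C(C)=C/CC[C@@](C)(O)C=C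
F5 | step 7 | (2E,6E,10E,14R,15E)-14-hydroxy-16-(2-hydroxy-3-methylphenyl)-2,6,10,14-tetramethylhexadeca-2,6,10,15-tetraenoic acid | OC(=O)/C(C)=C/CC/C(C)=C/CC/C(C)=C/CC[C@@](C)(O)/C=C/c1cccc(C)c1O
F6 | step 8 | 2-bromo-6-methylcyclohexa-2,5-diene-1,4-dione | CC1=CC(=O)C=C(Br)C1=O
F7 | step 8 | 2-bromo-6-methylbenzene-1,4-diol | Cc1cc(O)cc(Br)c1O
F8 | step 8 | [(2-bromo-6-methyl-1,4-phenylene)bis(oxy)]bis(tert-butyldimethylsilane) | Cc1cc(O[Si](C)(C)C(C)(C)C)cc(Br)c1O[Si](C)(C)C(C)(C)C
F9 | step 8 | (2E,6E,10E,14R)-16-{2,5-bis[(tert-butyldimethylsilyl)oxy]-3-methylphenyl}-14-hydroxy-2,6,10,14-tetramethylhexadeca-2,6,10-trienoic acid | OC(=O)/C(C)=C/CC/C(C)=C/CC/C(C)=C/CC[C@@](C)(O)CCc1cc(O[Si](C)(C)C(C)(C)C)cc(C)c1O[Si](C)(C)C(C)(C)C
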